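**Strategy.** The seven-membered ring is cut across C9–C10 and C6–C7 (guaiane numbering) into a C7–C8–C9 oxyallyl cation and a furan whose α-carbons are C6 and C10 and whose β-carbons (C5, C1) already carry the cyclopentane with the C4 carbinol. One (4+3) cycloaddition forms both bonds and sets C6 and C7. It exploits the 1,4-relation of O6 and the alkene carbon C10 across C5–C1 (a masked furan) and the 1,3-relation of C9H2 and the C7 isopropyl group, which are tied through sulfur in a cyclic oxyallyl cation from 5,5-dimethylthiolan-3-one. The precursors are this thiolanone and a silylated cyclopenta[c]furan carbinol made from (S)-linalool; Raney Ni later unveils isopropyl and CH2.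

Key step: step 8

Remark: locants follow the guaiane skeleton of the target (C1–C5 five-membered ring; C1, C5–C10 seven-membered ring; C4 carbinol, C6 acetoxy, C7 isopropyl, C8 angeloyloxy, C10 methyl); (S)-(+)-linalool of high enantiomeric purity and angelic anhydride are assumed to be commercial.

Step 1
Reactants: 1 (S)-(+)-linalool
Product: 2 (4S)-4-hydroxy-4-methylhex-5-enal (in equilibrium with its five-membered lactol)
Conditions: O3, CH2Cl2, −78 °C (Sudan red 7B end point); Me2S, −78 °C to rt
Reagents that add atoms: ozone, O=[O+][O-]
Why: Ozonolysis should cleave only the electron-rich trisubstituted alkene, since the vinyl group on the carbinol carbon reacts much more slowly, and the C4 stereocentre of linalool is not touched.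

Step 2
Reactants: 2 (4S)-4-hydroxy-4-methylhex-5-enal
Product: 3 (3S)-3-methylhept-1-en-6-yn-3-ol
Conditions: dimethyl (1-diazo-2-oxopropyl)phosphonate, K2CO3, MeOH, 0 °C to rt
Reagents that add atoms: dimethyl (1-diazo-2-oxopropyl)phosphonate, CC(=O)C(=[N+]=[N-])P(=O)(OC)OC
Why: The Seyferth–Gilbert homologation in its Ohira–Bestmann form should convert the aldehyde form of the lactol equilibrium into the terminal alkyne under mild conditions that leave the tertiary allylic alcohol alone.

Step 3
Reactants: 3 (3S)-3-methylhept-1-en-6-yn-3-ol
Product: 4 (3S)-3-methyloct-1-en-6-yn-3-ol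
Conditions: n-BuLi (2.1 equiv), THF, −78 °C; MeI (1.05 equiv), −78 to 0 °C; H2O
Reagents that add atoms: iodomethane, CI
Why: Double deprotonation gives the alkoxide/acetylide dianion, whose acetylide carbon should be methylated selectively by one equivalent of MeI (acetylide alkylation).

Step 4
Reactants: 4 (3S)-3-methyloct-1-en-6-yn-3-ol
Product: 5 (1S,3E)-3-ethylidene-1-methyl-2-methylidenecyclopentan-1-ol
Conditions: Pd(OAc)2 (5 mol %), PPh3 (10 mol %), benzene, 70 °C
Reagents that add atoms: none
Why: Palladium-catalysed 1,6-enyne cycloisomerization (Alder-ene type) should close the C1–C5 bond by hydropalladation of the alkyne, 5-exo carbopalladation of the vinyl group and β-hydride elimination of the only available ring hydrogen, giving the s-cis 1,3-diene with E ethylidene geometry from syn H–Pd addition.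

Step 5
Reactants: 5 (1S,3E)-3-ethylidene-1-methyl-2-methylidenecyclopentan-1-ol
Product: 8 (4S)-1,4-dimethyl-5,6-dihydro-4H-cyclopenta[c]furan-4-ol, via endoperoxide 6 (not isolated), via hydroxy enal 7 (not isolated)
Conditions: O2, hν (visible), tetraphenylporphyrin (cat.), CH2Cl2, −78 °C; Et3N, 0 °C; PPTS (cat.), rt
Reagents that add atoms: dioxygen, O=O
Why: Singlet oxygen should add [4+2] to the locked s-cis diene, Kornblum–DeLaMare rearrangement of the endoperoxide gives the γ-hydroxy enal, and mild acid cyclodehydrates it to the 3,4-fused furan with C6–H and C10–CH3 as α-carbons.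

Step 6
Reactants: 8 (4S)-1,4-dimethyl-5,6-dihydro-4H-cyclopenta[c]furan-4-ol
Product: 9 (4S)-4-[(diisopropylsilyl)oxy]-1,4-dimethyl-5,6-dihydro-4H-cyclopenta[c]furan
Conditions: iPr2SiHCl, imidazole, DMAP (cat.), DMF, rt
Reagents that add atoms: chlorodiisopropylsilane, CC(C)[SiH](Cl)C(C)C
Why: The small secondary chlorosilane should silylate even the tertiary carbinol (silyl ether formation), giving a bulky face-shielding group that later acts as the internal hydride donor.

Step 7
Reactants: 10 methyl sulfanylacetate; 11 methyl 3-methylbut-2-enoate
Product: 14 5,5-dimethylthiolan-3-one, via Michael adduct 12 (not isolated), via keto ester 13 (not isolated)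
Conditions: NaOMe (1.2 equiv), MeOH/toluene, reflux; then 20% aq H2SO4, reflux
Reagents that add atoms: none
Why: Thia-Michael addition, Dieckmann condensation and acidic hydrolysis with decarboxylation are the standard assembly of thiolan-3-ones, and both Dieckmann regioisomers converge on the same ketone.

Step 8
Reactants: 14 5,5-dimethylthiolan-3-one; 9 (4S)-4-[(diisopropylsilyl)oxy]-1,4-dimethyl-5,6-dihydro-4H-cyclopenta[c]furan
Product: 17 endo (4+3) cycloadduct: sulfur-bridged tetracyclic ketone, via chloro ketone 15 (not isolated), via oxyallyl cation 16 (not isolated)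
Conditions: 14 (2 equiv), NCS (1.9 equiv), CH2Cl2, 0 °C, filter; then 9, LiClO4 (3 M in Et2O), Et3N, 0 °C to rt
Reagents that add atoms: none
Why: NCS should chlorinate 14 at the only C–H carbon next to sulfur, and LiClO4/Et3N should ionise chloro ketone 15 to the sulfur-stabilised cyclic oxyallyl cation 16, which adds across the furan α-carbons in an asynchronous (4+3) cycloaddition (4π furan plus 2π allyl cation) forming C6–C7 and C9–C10. The closest known reaction type is the (4+3) cycloaddition of five-membered cyclic and heteroatom-stabilised oxyallyl cations from α-halo ketones with furans. The seven-membered carbocycle closes by this intermolecular suprafacial cycloaddition through the compact (endo) transition state, with C8–O over the furan β-carbons and the S–CMe2 bridge over the ring oxygen. C6, C7, C9 and C10 are set together: the ring-locked U-shape of the cation and the compact transition state put the S–CMe2 bridge, hence the future isopropyl carbon on C7, on the face of the bridging oxygen (cis to O6), while the C4 stereocentre of 9 fixes the absolute sense because the bulky OSiH(iPr)2 group blocks one furan face and the cation adds to the methyl-bearing face. The step needs regio-, endo- and facial selectivity: sulfur leaves the remote neopentylic terminus C7 with the larger LUMO coefficient to bond first to the unsubstituted, most nucleophilic α-carbon C6 and away from the methyl-bearing C10, an exo approach would press the bridge against the cyclopentane, and the silyloxy group shields the other face.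

Step 9
Reactants: 17 endo (4+3) cycloadduct
Product: 18 tetracyclic alcohol (C8–OH pointing toward the C1=C5 alkene, trans to the C7–CMe2 bond)
Conditions: LiBH4, THF, 0 °C to rt; aq NH4Cl
Reagents that add atoms: none
Why: One face of the bridging ketone is closed by the C1=C5 alkene and its fused ring, so hydride should enter from the side of the S–CMe2 bridge (substrate-controlled ketone reduction) and place the C8 hydroxyl trans to the C7 carbon substituent.

Step 10
Reactants: 18 tetracyclic alcohol
Product: 19 silylene-bridged thiabicyclic alcohol (C1=C10 alkene, H5 cis to O4 and O6, O4 and O6 joined by Si(iPr)2)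
Conditions: BF3·OEt2 (1.5 equiv), 2,6-di-tert-butyl-4-methylpyridine, CH2Cl2, −78 to −40 °C
Reagents that add atoms: none
Why: Proposed new method: BF3 should ionise the strained tertiary allylic C10–O bond of the oxygen bridge to a C10–C1–C5 allyl cation, and the Si–H held on O4 next to C5 delivers hydride through a five-membered transition state to C5 on the O4 face, which sets H5 cis to O4 and O6, leaves the tetrasubstituted C1=C10 alkene and lets the silyl cation close onto O6 as the silylene, while the sulfur bridge makes loss of a C9 proton impossible (strained bridgehead alkene); the closest known reaction types are the ionic hydrogenation of allylic ethers with a silane and a Lewis acid and the intramolecular hydride delivery from alkoxy hydrosilanes to β-oxygenated carbonyl and oxocarbenium carbons.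

Step 11
Reactants: 19 silylene-bridged thiabicyclic alcohol
Product: 20 4,6-O-(diisopropylsilylene)guai-1(10)-ene-4,6,8-triol (configuration of the target)
Conditions: Raney Ni (W-2, deactivated in acetone), EtOH, rt
Reagents that add atoms: none
Why: Raney Ni desulfurization should cleave both C–S bonds, turning the bridge into the C7 isopropyl group and the C9 methylene without touching C7 and C8, which are no longer epimerisable, or the tetrasubstituted alkene.

Step 12
Reactants: 20 4,6-O-(diisopropylsilylene)guai-1(10)-ene-4,6,8-triol
Product: 21 8-O-angelate of 20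
Conditions: LiN(SiMe3)2, THF, −78 °C; angelic anhydride, −78 to 0 °C
Reagents that add atoms: angelic anhydride, C/C=C(/C)C(=O)OC(=O)/C(C)=C\C
Why: Acylation of the lithium alkoxide of the only free hydroxyl with the anhydride at low temperature should give the angelate without Z to E isomerisation (alkoxide acylation).

Step 13
Reactants: 21 8-O-angelate of 20
Product: 22 4,6-dihydroxyguai-1(10)-en-8-yl angelate
Conditions: HF·pyridine, THF, 0 °C to rt
Reagents that add atoms: none
Why: Fluoride should cleave both Si–O bonds of the dialkoxysilane (silylene removal) without touching the ester or the alkene.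

Step 14
Reactants: 22 4,6-dihydroxyguai-1(10)-en-8-yl angelate
Product: 23 target, (4S,5R,6R,7R,8S)-6-acetoxy-4-hydroxyguai-1(10)-en-8-yl angelate
Conditions: Ac2O, pyridine, DMAP (cat.), CH2Cl2, 0 °C to rt
Reagents that add atoms: acetic anhydride, CC(=O)OC(C)=O
Why: Nucleophile-catalysed acetylation should take the secondary C6 hydroxyl and leave the unreactive tertiary C4 hydroxyl free.

**Compound list**

1 | (S)-(+)-linalool, (3S)-3,7-dimethylocta-1,6-dien-3-ol | C=C[C@@](C)(O)CCC=C(C)C | starting material
2 | (4S)-4-hydroxy-4-methylhex-5-enal (with its lactol) | C=C[C@@](C)(O)CCC=O | intermediate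
3 | (3S)-3-methylhept-1-en-6-yn-3-ol | C=C[C@@](C)(O)CCC#C | intermediate
4 | (3S)-3-methyloct-1-en-6-yn-3-ol | C=C[C@@](C)(O)CCC#CC | intermediate
5 | (1S,3E)-3-ethylidene-1-methyl-2-methylidenecyclopentan-1-ol | C=C1/C(=C/C)CC[C@]1(C)O | intermediate
6 | endoperoxide: 3,6-dihydro-1,2-dioxine fused to the cyclopentene, CH3 on the peroxide carbon (both epimers), (S) carbinol | CC1OOCC2=C1CC[C@]2(C)O | intermediate
7 | hydroxy enal: (5S)-5-hydroxy-2-(1-hydroxyethyl)-5-methylcyclopent-1-ene-1-carbaldehyde (both carbinol epimers) | CC(O)C1=C(C=O)[C@@](C)(O)CC1 | intermediate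
8 | (4S)-1,4-dimethyl-5,6-dihydro-4H-cyclopenta[c]furan-4-ol | Cc1occ2c1CC[C@]2(C)O | intermediate
9 | (4S)-4-[(diisopropylsilyl)oxy]-1,4-dimethyl-5,6-dihydro-4H-cyclopenta[c]furan | Cc1occ2c1CC[C@]2(C)O[SiH](C(C)C)C(C)C | intermediate
10 | methyl sulfanylacetate (methyl thioglycolate) | COC(=O)CS | starting material
11 | methyl 3-methylbut-2-enoate | COC(=O)C=C(C)C | starting material
12 | Michael adduct: methyl 3-[(2-methoxy-2-oxoethyl)sulfanyl]-3-methylbutanoate | COC(=O)CSC(C)(C)CC(=O)OC | intermediate
13 | keto ester: methyl 5,5-dimethyl-3-oxothiolane-2-carboxylate (racemic) | COC(=O)C1SC(C)(C)CC1=O | intermediate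
14 | 5,5-dimethylthiolan-3-one | CC1(C)CC(=O)CS1 | intermediate
15 | chloro ketone: 2-chloro-5,5-dimethylthiolan-3-one (racemic) | CC1(C)CC(=O)C(Cl)S1 | intermediate
16 | oxyallyl cation: 2-oxidoallyl/thionium zwitterion of 14 (lithium-bound) | CC1(C)C=C([O-])C=[S+]1 | intermediate
17 | endo (4+3) cycloadduct: 8-oxabicyclo[3.2.1]oct-6-en-3-one core (C6, C7, C8=O, C9, C10, O bridging C6 and C10); S–C(CH3)2 bridge from C9 to C7 on the face of the bridging O; C1=C5 alkene fused to the cyclopentene; at C4 methyl on the ketone face and OSiH(iPr)2 on the face of the bridging O; methyl on C10 | C[C@@]12O[C@@H](C3=C1CC[C@]3(C)O[SiH](C(C)C)C(C)C)[C@H]1C(=O)[C@@H]2SC1(C)C | intermediate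
18 | tetracyclic alcohol: 17 with C8–OH in place of C8=O, the hydroxyl pointing toward the C1=C5 alkene, trans to the C7–CMe2 bond | C[C@@]12O[C@@H](C3=C1CC[C@]3(C)O[SiH](C(C)C)C(C)C)[C@H]1[C@@H](O)[C@@H]2SC1(C)C | intermediate
19 | silylene-bridged thiabicyclic alcohol: hydroazulene with C1=C10 alkene, H5 cis to O4 and O6, O4 and O6 joined by Si(iPr)2, S–C(CH3)2 bridge from C9 to C7 cis to O6, C8–OH trans to the C7–CMe2 bond | CC1=C2CC[C@]3(C)O[Si](C(C)C)(C(C)C)O[C@@H]([C@@H]23)[C@H]4[C@@H](O)[C@@H]1SC4(C)C | intermediate
20 | 4,6-O-(diisopropylsilylene)guai-1(10)-ene-4,6,8-triol: O4, H5, O6 and the C7 isopropyl on one face, O8 on the other | CC1=C2CC[C@]3(C)O[Si](C(C)C)(C(C)C)O[C@@H]([C@@H]23)[C@H](C(C)C)[C@@H](O)C1 | intermediate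
21 | 8-O-angelate of 20 | CC1=C2CC[C@]3(C)O[Si](C(C)C)(C(C)C)O[C@@H]([C@@H]23)[C@H](C(C)C)[C@@H](OC(=O)/C(C)=C\C)C1 | intermediate
22 | 4,6-dihydroxyguai-1(10)-en-8-yl angelate (6-deacetyl target) | C/C=C(/C)C(=O)O[C@H]1CC(C)=C2CC[C@](C)(O)[C@H]2[C@H](O)[C@@H]1C(C)C | intermediate
23 | (4S,5R,6R,7R,8S)-6-acetoxy-4-hydroxyguai-1(10)-en-8-yl (Z)-2-methylbut-2-enoate | C/C=C(/C)C(=O)O[C@H]1CC(C)=C2CC[C@](C)(O)[C@H]2[C@H](OC(C)=O)[C@@H]1C(C)C | target

**Count.** Total: 14 steps. Longest linear sequence: 13 steps (steps 1–6 and 8–14).

**Steps most likely to fail**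

Step 10 (proposed new method). The allyl cation may be captured by the C8 hydroxyl or lose a methyl proton before the hydride arrives, or the Lewis acid may strip the silyl ether. The fallback uses known chemistry only, fixing C5 by hydrogenation and forming the alkene by elimination. It sets out from 18. Bu4NF should remove the silyl group to give the sulfur-bridged tetracyclic diol F1, and Raney Ni in EtOH should give the desulfurized tricyclic diol F2. Hydroxyl-directed hydrogenation with [Ir(cod)(PCy3)(py)]PF6 and H2, in which the allylic C4 hydroxyl and the ring oxygen both sit on the exo face, should add H1 and H5 from that face to give the saturated tricyclic diol F3. LiN(SiMe3)2 and angelic anhydride should acylate the secondary C8 hydroxyl to give the angelate F4. Me3SiOTf with 2,6-lutidine should silylate the C4 hydroxyl and the bridging oxygen and cleave the tertiary C10–O bond with loss of H1, giving the bis(trimethylsilyl) ether F5. HF·pyridine then brings the route back at 22. The weak point of this fallback is competing elimination toward C9, which is no longer a bridgehead.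

Step 8 (key step). The cation may alkylate the free furan α-carbon C6 without closing the second bond, the base may attack the Si–H group, or the face bias may be small. The fallback separates the hydride-donor silyl group from the cycloaddition and generates the cation by solvolysis. It sets out from 8. Et3SiCl and imidazole should give the triethylsilyl ether F6. Chloro ketone 15, prepared as in step 8, is ionised with Et3N in CF3CH2OH in the presence of F6, which should give the triethylsilyl cycloadduct F7. Bu4NF should give the hydroxy ketone F8, and iPr2SiHCl with imidazole brings the route back at 17.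

Step 11. The C1=C10 alkene may shift toward C9 or be partly saturated while the allylic C9–S bond is cleaved. The fallback reverses the order of steps 10 and 11. It sets out from 18, where no C–S bond is allylic. Raney Ni in THF should give the desulfurized tricyclic silyl ether alcohol F9, and the BF3-triggered hydride transfer of step 10 applied to F9 brings the route back at 20.

**Further compounds**

F1 | step 10 | sulfur-bridged tetracyclic diol (18 without the silyl group) | C[C@@]12O[C@@H](C3=C1CC[C@]3(C)O)[C@H]1[C@@H](O)[C@@H]2SC1(C)C
F2 | step 10 | desulfurized tricyclic diol (C7 isopropyl, C9H2, C1=C5 alkene) | C[C@@]12O[C@@H](C3=C1CC[C@]3(C)O)[C@H](C(C)C)[C@@H](O)C2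
F3 | step 10 | saturated tricyclic diol (H1 and H5 on the face of the bridging oxygen) | C[C@@]12O[C@@H]([C@H]3[C@@H]1CC[C@]3(C)O)[C@H](C(C)C)[C@@H](O)C2
F4 | step 10 | 8-O-angelate of F3 | C[C@@]12O[C@@H]([C@H]3[C@@H]1CC[C@]3(C)O)[C@H](C(C)C)[C@@H](OC(=O)/C(C)=C\C)C2
F5 | step 10 | 4,6-bis(trimethylsilyl) ether of 22 | C/C=C(/C)C(=O)O[C@H]1CC(C)=C2CC[C@](C)(O[Si](C)(C)C)[C@H]2[C@H](O[Si](C)(C)C)[C@@H]1C(C)C
F6 | step 8 | (4S)-1,4-dimethyl-4-[(triethylsilyl)oxy]-5,6-dihydro-4H-cyclopenta[c]furan | Cc1occ2c1CC[C@]2(C)O[Si](CC)(CC)CC
F7 | step 8 | triethylsilyl analogue of cycloadduct 17 | C[C@@]12O[C@@H](C3=C1CC[C@]3(C)O[Si](CC)(CC)CC)[C@H]1C(=O)[C@@H]2SC1(C)C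
F8 | step 8 | hydroxy ketone (17 with free C4 hydroxyl) | C[C@@]12O[C@@H](C3=C1CC[C@]3(C)O)[C@H]1C(=O)[C@@H]2SC1(C)C
F9 | step 11 | desulfurized tricyclic alcohol keeping the OSiH(iPr)2 group (C7 isopropyl, C9H2, C1=C5 alkene, oxygen bridge intact) | C[C@@]12O[C@@H](C3=C1CC[C@]3(C)O[SiH](C(C)C)C(C)C)[C@H](C(C)C)[C@@H](O)C2
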